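## Retrosynthetic overview

1. Target 21 (azulene numbering: C1 OAc, C3 OH/i‑Pr, C3a H, C4 O‑anisoyl, C6=C7, C8a Me) ⇒ ring-closing metathesis at C6=C7 from diene 20; the C4 and C1 esters come from triol 15.
2. Triol 15 ⇒ methylenation at C7 and chelation-controlled methallylation at C4 of the bicyclic lactol aldehyde 12.
3. Aldehyde 12 ⇒ C3–C3a bond by a lactol-templated, desymmetrising intramolecular aldol addition of the acyclic keto-dialdehyde 10 (one stereocentre), which closes the cyclopentane and sets C3, C3a and quaternary C8a together.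
4. Keto-dialdehyde 10 ⇒ double ozonolysis of the diallyl aldol 8 ⇒ proline aldol of 3-methylbutan-2-one (7) with 2,2-diallylpropanal (6), made from propanenitrile (1) and two equivalents of allyl bromide (2).
5. Enabling feature: C3(OH)–C3a–C4(O) is an aldol retron, and quaternary C8a carries two branches (C8–C7 and C3a–C4) that become identical CH2–CHO groups once C5–C6 is excised from the cycloheptene; the C1 oxygen is cis to C8 and can tie that branch up as a lactol. Ring order: temporary oxolane and cyclopentane (step 5), cycloheptene last (step 10).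

Key step: step 5

Remark on the chemistry: hemiacetal carbons (in 11, 12, 14) equilibrate and are written without configuration, as is the iodomethyl-bearing carbon of the fallback oxolanes; atom numbers in the text are those of the target.

## Route

Step 1
Reactants: 1 propanenitrile; 2 3-bromoprop-1-ene (allyl bromide; two equivalents in all, one for each alkylation)
Product: 4 2-methyl-2-(prop-2-en-1-yl)pent-4-enenitrile, via 2-methylpent-4-enenitrile 3 (not isolated)
Conditions: LiN(i-Pr)2 (1.05 equiv), THF, −78 °C, then 2 (1.0 equiv), −78 → 0 °C; recool, LiN(i-Pr)2 (1.15 equiv), −78 °C, then 2 (1.3 equiv), −78 °C → rt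
Reagents that add atoms: 3-bromoprop-1-ene (the second equivalent of 2, which alkylates 3), C=CCBr
Why: Two successive SN2 alkylations of the nitrile-stabilised carbanion, each with one equivalent of the allylic bromide, should give the achiral diallylated nitrile, so no stereocentre has to be controlled.

Step 2
Reactants: 4 2-methyl-2-(prop-2-en-1-yl)pent-4-enenitrile
Product: 6 2-methyl-2-(prop-2-en-1-yl)pent-4-enal, via N-aluminated imine 5 (not isolated)
Conditions: i-Bu2AlH (1.3 equiv), CH2Cl2, −78 → 0 °C; then 1 M HCl, 0 °C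
Reagents that add atoms: water, O
Why: Partial reduction of a nitrile by a dialkylaluminium hydride stops at the N-aluminated imine, which is hydrolysed to the aldehyde; the quaternary α-carbon excludes enolisation and no stereocentre is formed.

Step 3
Reactants: 6 2-methyl-2-(prop-2-en-1-yl)pent-4-enal; 7 3-methylbutan-2-one
Product: 8 (5S)-5-hydroxy-2,6-dimethyl-6-(prop-2-en-1-yl)non-8-en-3-one
Conditions: D-proline (30 mol %), 7/DMSO 1:4, rt, 3–5 d
Reagents that add atoms: none
Why: In this proline-catalysed direct aldol addition the enamine should form only on the methyl side of 7 and add to the non-enolisable neopentyl-type aldehyde through the hydrogen-bonded chair transition state, D-proline giving the (S)-carbinol (future C1), the mirror image of the known L-proline/acetone/pivalaldehyde outcome.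

Step 4
Reactants: 8 (5S)-5-hydroxy-2,6-dimethyl-6-(prop-2-en-1-yl)non-8-en-3-one
Product: 10 3-[(1S)-1-hydroxy-4-methyl-3-oxopentyl]-3-methylpentanedial, via bis-ozonide 9 (not isolated)
Conditions: O3, CH2Cl2, −78 °C; then Me2S, −78 °C → rt
Reagents that add atoms: ozone, O=[O+][O-] (one equivalent per alkene)
Why: Ozonolysis with reductive work-up should cleave both terminal alkenes to CH2CHO groups, which makes the two arms on the quaternary carbon constitutionally identical (the carbon becomes prochiral, the carbinol centre is untouched), and the product is expected to exist mainly as its five-membered lactols.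

Step 5
Reactants: 10 3-[(1S)-1-hydroxy-4-methyl-3-oxopentyl]-3-methylpentanedial
Product: 12 (3aR,4R,5R,6aS)-2,5-dihydroxy-3a-methyl-5-(propan-2-yl)hexahydro-2H-cyclopenta[b]furan-4-carbaldehyde (anomeric mixture), via cis-lactol 11 (not isolated)
Conditions: D-proline (20 mol %), CH2Cl2 (0.05 M), rt, 24–48 h
Reagents that add atoms: none
Why: The C1 hydroxyl closes reversibly onto either CH2CHO arm (5-exo-trig hemiacetal formation) and D-proline condenses with the remaining aldehyde to an E-enamine, whose nucleophilic carbon (future C3a) adds to the isopropyl ketone carbon (future C3) in a 5-(enolexo)-exo-trig aldol addition while the carboxylic acid protonates the developing alkoxide, and hydrolysis of the iminium ion returns the catalyst. The closest known reaction type is the proline-catalysed intramolecular enolexo aldolisation of dicarbonyl compounds with an aldehyde donor and a ketone acceptor, including its desymmetrising variants on dialdehydes. C8a is controlled by the lactol: the lactols interconvert through the open form faster than they cyclise, and only lactol 11, in which the free arm and the ketone arm are cis on the oxolane, can reach a cis-fused bicyclo[3.3.0] transition state, so the arm cis to the C1 oxygen becomes C8 and the other becomes C3a–C4. C3a is controlled by the bicyclic template, the bulky enamine taking the convex face (formyl cis to the angular methyl, trans to C8, which is the later trans ring fusion), and this is also the enamine face that D-proline attacks, so catalyst and substrate are matched. C3 is controlled by the compact hydrogen-bonded transition state, in which the ketone oxygen points towards the enamine nitrogen and its acid and the isopropyl group avoids the enamine carbon, which places the new hydroxyl cis to the formyl group. The step needs the aldehyde to act as donor and the ketone as acceptor (secured by enamine catalysis, which activates the aldehyde far faster than the ketone), the choice between the two arms (secured by the lactol and the cis C1–O/C8 relationship), and a stop at the aldol stage without dehydration (secured by the mild, base-free conditions).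

Step 6
Reactants: 12 (3aR,4R,5R,6aS)-2,5-dihydroxy-3a-methyl-5-(propan-2-yl)hexahydro-2H-cyclopenta[b]furan-4-carbaldehyde; 13 3-bromo-2-methylprop-1-ene
Product: 14 (3aR,4S,5R,6aS)-4-[(1S)-1-hydroxy-3-methylbut-3-en-1-yl]-3a-methyl-5-(propan-2-yl)hexahydro-2H-cyclopenta[b]furan-2,5-diol
Conditions: In (powder, 1.3 equiv), 13 (1.3 equiv), THF/H2O 1:1, 0 °C, 1 h
Reagents that add atoms: none
Why: In this Barbier-type allylation the free aldehyde should react far faster than the lactol-masked one, and a chelate of trivalent indium between the aldehyde oxygen and the cis tertiary hydroxyl fixes the carbonyl so that the nucleophile enters opposite to the quaternary ring carbon (chelation control; the open model with that carbon as the large group predicts the same face), setting C4 as S.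

Step 7
Reactants: 14 (3aR,4S,5R,6aS)-4-[(1S)-1-hydroxy-3-methylbut-3-en-1-yl]-3a-methyl-5-(propan-2-yl)hexahydro-2H-cyclopenta[b]furan-2,5-diol
Product: 15 (1R,3S,4R,5S)-5-[(1S)-1-hydroxy-3-methylbut-3-en-1-yl]-4-methyl-1-(propan-2-yl)-4-(prop-2-en-1-yl)cyclopentane-1,3-diol
Conditions: Ph3PCH3Br (6 equiv), KOt-Bu (5.5 equiv), THF, 0 °C → rt
Reagents that add atoms: methyltriphenylphosphonium bromide, C[P+](c1ccccc1)(c1ccccc1)c1ccccc1.[Br-]
Why: Wittig methylenation of the ring-opened hydroxy-aldehyde tautomer of the lactol should unveil the allyl group on C8a and the free C1 hydroxyl in one operation and removes the undefined hemiacetal centre, with no other stereocentre touched.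

Step 8
Reactants: 15 (1R,3S,4R,5S)-5-[(1S)-1-hydroxy-3-methylbut-3-en-1-yl]-4-methyl-1-(propan-2-yl)-4-(prop-2-en-1-yl)cyclopentane-1,3-diol
Product: 18 (1S,2R,3S,4R)-4-hydroxy-3-[(1S)-1-hydroxy-3-methylbut-3-en-1-yl]-2-methyl-4-(propan-2-yl)-2-(prop-2-en-1-yl)cyclopentyl acetate, via cyclic phenylboronate 16 (not isolated), via acetylated phenylboronate 17 (not isolated)
Conditions: PhB(OH)2 (1.05 equiv), toluene, 4 Å sieves, 50 °C; then Ac2O, pyridine, DMAP (cat.), rt; then 30% H2O2, aq NaHCO3, THF, 0 °C
Reagents that add atoms: acetic anhydride, CC(=O)OC(C)=O; phenylboronic acid, OB(O)c1ccccc1 (its atoms stay only in 16 and 17)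
Why: Transient boronate protection relies on the fact that only the cis-related C3 and C4 hydroxyls can span a six-membered dioxaborinane (the C1 hydroxyl lies on the other face), so the DMAP-catalysed acetylation is confined to the C1 hydroxyl and mild peroxide oxidation of the aryl–boron bond then releases the diol without touching a stereocentre.

Step 9
Reactants: 18 (1S,2R,3S,4R)-4-hydroxy-3-[(1S)-1-hydroxy-3-methylbut-3-en-1-yl]-2-methyl-4-(propan-2-yl)-2-(prop-2-en-1-yl)cyclopentyl acetate; 19 4-methoxybenzoyl chloride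
Product: 20 (1S)-1-[(1S,2R,3S,5R)-3-(acetyloxy)-5-hydroxy-2-methyl-5-(propan-2-yl)-2-(prop-2-en-1-yl)cyclopentyl]-3-methylbut-3-en-1-yl 4-methoxybenzoate
Conditions: 19 (1.5 equiv), Et3N, DMAP (0.5 equiv), CH2Cl2, 0 °C → rt
Reagents that add atoms: none
Why: In this nucleophile-catalysed acylation only the secondary C4 hydroxyl should be esterified, the tertiary C3 hydroxyl being inert under these conditions, and the configuration at C4 is retained because its C–O bond is not broken.

Step 10
Reactants: 20 (1S)-1-[(1S,2R,3S,5R)-3-(acetyloxy)-5-hydroxy-2-methyl-5-(propan-2-yl)-2-(prop-2-en-1-yl)cyclopentyl]-3-methylbut-3-en-1-yl 4-methoxybenzoate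
Product: 21 (1S,3R,3aS,4S,8aR)-1-(acetyloxy)-3-hydroxy-6,8a-dimethyl-3-(propan-2-yl)-1,2,3,3a,4,5,8,8a-octahydroazulen-4-yl 4-methoxybenzoate (target)
Conditions: second-generation Grubbs catalyst RuCl2(=CHPh)(H2IMes)(PCy3) (5 mol %), CH2Cl2 (2 mM), 40 °C
Reagents that add atoms: none
Why: Ring-closing olefin metathesis between the monosubstituted and the 1,1-disubstituted alkene should give the trisubstituted C6=C7 bond of the cycloheptene with loss of ethene, the trans disposition of the two arms set in step 5 making the ring fusion trans, and no stereocentre is touched.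

## Compound list

1 | propanenitrile | CCC#N | starting material
2 | 3-bromoprop-1-ene | C=CCBr | starting material
3 | 2-methylpent-4-enenitrile (racemic) | C=CCC(C)C#N | intermediate
4 | 2-methyl-2-(prop-2-en-1-yl)pent-4-enenitrile | C=CCC(C)(CC=C)C#N | intermediate
5 | N-[bis(2-methylpropyl)alumanyl]-2-methyl-2-(prop-2-en-1-yl)pent-4-en-1-imine | C=CCC(C)(CC=C)C=N[Al](CC(C)C)CC(C)C | intermediate
6 | 2-methyl-2-(prop-2-en-1-yl)pent-4-enal | C=CCC(C)(CC=C)C=O | intermediate
7 | 3-methylbutan-2-one | CC(C)C(C)=O | starting material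
8 | (5S)-5-hydroxy-2,6-dimethyl-6-(prop-2-en-1-yl)non-8-en-3-one | CC(C)C(=O)C[C@H](O)C(C)(CC=C)CC=C | intermediate
9 | (5S)-5-hydroxy-2,6-dimethyl-7-(1,2,4-trioxolan-3-yl)-6-[(1,2,4-trioxolan-3-yl)methyl]heptan-3-one (bis-ozonide, ring carbons undefined) | CC(C)C(=O)C[C@H](O)C(C)(CC1OCOO1)CC1OCOO1 | intermediate
10 | 3-[(1S)-1-hydroxy-4-methyl-3-oxopentyl]-3-methylpentanedial | CC(C)C(=O)C[C@H](O)C(C)(CC=O)CC=O | intermediate
11 | 2-[(2S,3S)-5-hydroxy-3-methyl-2-(3-methyl-2-oxobutyl)oxolan-3-yl]acetaldehyde (free arm cis to the ketone arm; anomers) | O=CC[C@@]1(C)CC(O)O[C@H]1CC(=O)C(C)C | intermediate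
12 | (3aR,4R,5R,6aS)-2,5-dihydroxy-3a-methyl-5-(propan-2-yl)hexahydro-2H-cyclopenta[b]furan-4-carbaldehyde (cis-fused; CHO and 5-OH on the convex face; anomers) | O=C[C@@H]1[C@@]2(C)CC(O)O[C@H]2C[C@@]1(O)C(C)C | intermediate
13 | 3-bromo-2-methylprop-1-ene | C=C(C)CBr | starting material
14 | (3aR,4S,5R,6aS)-4-[(1S)-1-hydroxy-3-methylbut-3-en-1-yl]-3a-methyl-5-(propan-2-yl)hexahydro-2H-cyclopenta[b]furan-2,5-diol (anomers) | C=C(C)C[C@H](O)[C@@H]1[C@@]2(C)CC(O)O[C@H]2C[C@@]1(O)C(C)C | intermediate
15 | (1R,3S,4R,5S)-5-[(1S)-1-hydroxy-3-methylbut-3-en-1-yl]-4-methyl-1-(propan-2-yl)-4-(prop-2-en-1-yl)cyclopentane-1,3-diol | C=C(C)C[C@H](O)[C@@H]1[C@@](C)(CC=C)[C@@H](O)C[C@@]1(O)C(C)C | intermediate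
16 | cyclic phenylboronate (2-phenyl-1,3,2-dioxaborinane) of 15 across the tertiary hydroxyl and the side-chain hydroxyl, ring hydroxyl free, stereocentres as in 15 | C=C(C)C[C@@H]1OB(c2ccccc2)O[C@@]2(C(C)C)C[C@H](O)[C@](C)(CC=C)[C@@H]12 | intermediate
17 | acetate of 16 at the free ring hydroxyl, stereocentres as in 15 | C=C(C)C[C@@H]1OB(c2ccccc2)O[C@@]2(C(C)C)C[C@H](OC(C)=O)[C@](C)(CC=C)[C@@H]12 | intermediate
18 | (1S,2R,3S,4R)-4-hydroxy-3-[(1S)-1-hydroxy-3-methylbut-3-en-1-yl]-2-methyl-4-(propan-2-yl)-2-(prop-2-en-1-yl)cyclopentyl acetate | C=C(C)C[C@H](O)[C@@H]1[C@@](C)(CC=C)[C@@H](OC(C)=O)C[C@@]1(O)C(C)C | intermediate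
19 | 4-methoxybenzoyl chloride | COc1ccc(C(Cl)=O)cc1 | starting material
20 | (1S)-1-[(1S,2R,3S,5R)-3-(acetyloxy)-5-hydroxy-2-methyl-5-(propan-2-yl)-2-(prop-2-en-1-yl)cyclopentyl]-3-methylbut-3-en-1-yl 4-methoxybenzoate | COc1ccc(C(=O)O[C@@H](CC(C)=C)[C@@H]2[C@@](C)(CC=C)[C@@H](OC(C)=O)C[C@@]2(O)C(C)C)cc1 | intermediate
21 | (1S,3R,3aS,4S,8aR)-1-(acetyloxy)-3-hydroxy-6,8a-dimethyl-3-(propan-2-yl)-1,2,3,3a,4,5,8,8a-octahydroazulen-4-yl 4-methoxybenzoate | COc1ccc(C(=O)O[C@H]2CC(C)=CC[C@@]3(C)[C@@H](OC(C)=O)C[C@@](O)(C(C)C)[C@H]23)cc1 | target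

## Step count and risks

Total step count: 10. Longest linear sequence: 10 steps (from propanenitrile 1; compounds 2, 7, 13 and 19 are bought).

**Step 5 (key step).** Part of the cyclisation may run through the open-chain dialdehyde, in which both arms are free, so that the choice of arm (configuration at C8a) is eroded, and the aldol may dehydrate. The fallback replaces the dynamic lactol by a fixed tether and sets out from 8. Iodoetherification (I2, NaHCO3, MeCN, 0 °C) closes the C1 hydroxyl irreversibly onto one allyl group. The isomer with the remaining allyl group cis to the ketone side chain, 1-[(2S,3S)-5-(iodomethyl)-3-methyl-3-(prop-2-en-1-yl)oxolan-2-yl]-3-methylbutan-2-one F1, is separated from its epimer 1-[(2S,3R)-5-(iodomethyl)-3-methyl-3-(prop-2-en-1-yl)oxolan-2-yl]-3-methylbutan-2-one F2, which is returned to 8 with Zn dust. Oxidative cleavage of the alkene of F1 under conditions that spare the alkyl iodide (OsO4 cat., NaIO4, 2,6-lutidine, dioxane/H2O) gives the single aldehyde 2-[(2S,3R)-5-(iodomethyl)-3-methyl-2-(3-methyl-2-oxobutyl)oxolan-3-yl]acetaldehyde F3. The same D-proline aldolisation, now with only one possible arm, should give (3aR,4R,5R,6aS)-5-hydroxy-2-(iodomethyl)-3a-methyl-5-(propan-2-yl)hexahydro-2H-cyclopenta[b]furan-4-carbaldehyde F4. Methallylation as in step 6 gives (3aR,4S,5R,6aS)-4-[(1S)-1-hydroxy-3-methylbut-3-en-1-yl]-2-(iodomethyl)-3a-methyl-5-(propan-2-yl)hexahydro-2H-cyclopenta[b]furan-5-ol F5. Reductive opening of the β-iodo ether (Zn, NH4Cl, EtOH, 70 °C) restores the allyl group and the free hydroxyl, and the route is rejoined at 15.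

**Step 6.** The ring-opened lactol may be allylated as well (over-addition), and facial control may be incomplete if the aldehyde reacts without chelation in water. The fallback masks the lactol at the lactone level and uses a Lewis-acid chelate; it sets out from 12. Oxidation with TEMPO (cat.) and PhI(OAc)2 in CH2Cl2 converts only the lactol, giving (3aR,4R,5R,6aS)-5-hydroxy-3a-methyl-2-oxo-5-(propan-2-yl)hexahydro-2H-cyclopenta[b]furan-4-carbaldehyde F6. Chelation-controlled addition of tributyl(2-methylprop-2-en-1-yl)stannane with MgBr2·OEt2 (CH2Cl2, −78 → −20 °C) should give (3aR,4S,5R,6aS)-5-hydroxy-4-[(1S)-1-hydroxy-3-methylbut-3-en-1-yl]-3a-methyl-5-(propan-2-yl)hexahydro-2H-cyclopenta[b]furan-2-one F7. Reduction of the lactone with i-Bu2AlH (CH2Cl2, −78 °C) returns to the route at lactol 14.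

**Step 3.** Enamine formation from the hindered ketone and addition to the neopentyl aldehyde may be slow, giving low conversion or eroded enantioselectivity. The fallback uses an auxiliary-controlled acetate aldol and sets out from 6. The tin enolate of (4R)-3-acetyl-4-(propan-2-yl)-1,3-thiazolidine-2-thione (Sn(OTf)2, N-ethylpiperidine, CH2Cl2, −78 °C; divalent tin chelated by the thione, closed chair transition state) should give (3S)-3-hydroxy-4-methyl-1-[(4R)-4-(propan-2-yl)-2-sulfanylidene-1,3-thiazolidin-3-yl]-4-(prop-2-en-1-yl)hept-6-en-1-one F8, the minor diastereomer being removed by chromatography. Aminolysis with MeNH(OMe)·HCl and imidazole gives (3S)-3-hydroxy-N-methoxy-N,4-dimethyl-4-(prop-2-en-1-yl)hept-6-enamide F9. Addition of i-PrMgCl (excess, THF, 0 °C) gives the isopropyl ketone and rejoins the route at 8.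

## Further compounds

F1 | step 5 | 1-[(2S,3S)-5-(iodomethyl)-3-methyl-3-(prop-2-en-1-yl)oxolan-2-yl]-3-methylbutan-2-one | C=CC[C@@]1(C)CC(CI)O[C@H]1CC(=O)C(C)C
F2 | step 5 | 1-[(2S,3R)-5-(iodomethyl)-3-methyl-3-(prop-2-en-1-yl)oxolan-2-yl]-3-methylbutan-2-one | C=CC[C@]1(C)CC(CI)O[C@H]1CC(=O)C(C)C
F3 | step 5 | 2-[(2S,3R)-5-(iodomethyl)-3-methyl-2-(3-methyl-2-oxobutyl)oxolan-3-yl]acetaldehyde | O=CC[C@@]1(C)CC(CI)O[C@H]1CC(=O)C(C)C
F4 | step 5 | (3aR,4R,5R,6aS)-5-hydroxy-2-(iodomethyl)-3a-methyl-5-(propan-2-yl)hexahydro-2H-cyclopenta[b]furan-4-carbaldehyde | O=C[C@@H]1[C@@]2(C)CC(CI)O[C@H]2C[C@@]1(O)C(C)C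
F5 | step 5 | (3aR,4S,5R,6aS)-4-[(1S)-1-hydroxy-3-methylbut-3-en-1-yl]-2-(iodomethyl)-3a-methyl-5-(propan-2-yl)hexahydro-2H-cyclopenta[b]furan-5-ol | C=C(C)C[C@H](O)[C@@H]1[C@@]2(C)CC(CI)O[C@H]2C[C@@]1(O)C(C)C
F6 | step 6 | (3aR,4R,5R,6aS)-5-hydroxy-3a-methyl-2-oxo-5-(propan-2-yl)hexahydro-2H-cyclopenta[b]furan-4-carbaldehyde | O=C[C@@H]1[C@@]2(C)CC(=O)O[C@H]2C[C@@]1(O)C(C)C
F7 | step 6 | (3aR,4S,5R,6aS)-5-hydroxy-4-[(1S)-1-hydroxy-3-methylbut-3-en-1-yl]-3a-methyl-5-(propan-2-yl)hexahydro-2H-cyclopenta[b]furan-2-one | C=C(C)C[C@H](O)[C@@H]1[C@@]2(C)CC(=O)O[C@H]2C[C@@]1(O)C(C)C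
F8 | step 3 | (3S)-3-hydroxy-4-methyl-1-[(4R)-4-(propan-2-yl)-2-sulfanylidene-1,3-thiazolidin-3-yl]-4-(prop-2-en-1-yl)hept-6-en-1-one | CC(C)[C@@H]1CSC(=S)N1C(=O)C[C@H](O)C(C)(CC=C)CC=C
F9 | step 3 | (3S)-3-hydroxy-N-methoxy-N,4-dimethyl-4-(prop-2-en-1-yl)hept-6-enamide | CON(C)C(=O)C[C@H](O)C(C)(CC=C)CC=C
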